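The two aryl–CH2 bonds of the prenyl groups, at C3' of ring A (the resorcinol-type ketone ring) and at C5 of ring B (the catechol ring), are disconnected back to the adjacent phenolic oxygens O4' and O4. Because each prenylated carbon lies ortho to such an oxygen, one double aromatic Claisen rearrangement of a bis(1,1-dimethylallyl) ether should move both five-carbon units from oxygen to carbon in a single operation. The precursor is the prenyl-free (R)-ketol, built from methyl (R)-glycidate, carrying the two tertiary allyl ethers, a free hydrogen-bonded 2'-OH, a 3-OMOM group that blocks the other ortho site of ring B, and an α-OTBS group that guards the stereocentre.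

Key step: step 12

Remark: primed positions belong to ring A, unprimed ring positions to ring B, and C2 is the carbinol carbon. The target is (R) at C2. The C2–O bond of methyl (R)-glycidate is never broken and the priority order O > C=O > CH2 > H holds in every intermediate, so the descriptor stays (R) throughout. In step 12 the ring B ether is assumed to rearrange first; the order has no effect on the product.

Step 1
Reactants: 1 5-bromosalicylaldehyde
Product: 2 2-(benzyloxy)-5-bromobenzaldehyde
Conditions: BnBr, K2CO3, DMF, rt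
Reagents that add atoms: benzyl bromide, BrCc1ccccc1
Why: Williamson ether synthesis in which the phenoxide displaces the benzylic bromide, masking the oxygen that becomes O4 of ring B as a benzyl ether removable later without acid.

Step 2
Reactants: 2 2-(benzyloxy)-5-bromobenzaldehyde
Product: 4 2-(benzyloxy)-5-bromophenol, via 2-(benzyloxy)-5-bromophenyl formate 3 (not isolated)
Conditions: mCPBA, CH2Cl2, rt; then K2CO3, MeOH, rt
Reagents that add atoms: mCPBA, O=C(OO)c1cccc(Cl)c1
Why: Baeyer–Villiger (Dakin-type) oxidation in which the electron-rich ortho-alkoxyaryl group migrates in preference to hydride to give the aryl formate, which is transesterified to the phenol that becomes O3 of ring B.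

Step 3
Reactants: 4 2-(benzyloxy)-5-bromophenol
Product: 5 1-(benzyloxy)-4-bromo-2-(methoxymethoxy)benzene
Conditions: MOMCl, i-Pr2NEt, CH2Cl2, 0 °C to rt
Reagents that add atoms: chloromethyl methyl ether, COCCl
Why: O-alkylation of the phenol by the α-chloro ether under amine base (acetal formation) installs a MOM group that is stable to organometallics, hydrogenolysis, DBU and heat.

Step 4
Reactants: 5 1-(benzyloxy)-4-bromo-2-(methoxymethoxy)benzene; 6 methyl (R)-glycidate
Product: 8 methyl (2R)-3-[4-(benzyloxy)-3-(methoxymethoxy)phenyl]-2-hydroxypropanoate, via 4-(benzyloxy)-3-(methoxymethoxy)phenylmagnesium bromide 7 (not isolated)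
Conditions: Mg, THF, reflux; then CuI (10 mol %), 6, THF, −40 to −20 °C
Reagents that add atoms: none
Why: Grignard formation followed by CuI-catalysed SN2 opening of the epoxide at its unsubstituted carbon, which outpaces addition to the ester at low temperature; the C2–O bond is untouched, so the (R) configuration of 6 is carried unchanged into the aryl lactate.

Step 5
Reactants: 8 methyl (2R)-3-[4-(benzyloxy)-3-(methoxymethoxy)phenyl]-2-hydroxypropanoate
Product: 9 methyl (2R)-3-[4-(benzyloxy)-3-(methoxymethoxy)phenyl]-2-[(tert-butyldimethylsilyl)oxy]propanoate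
Conditions: TBSCl, imidazole, DMF, rt
Reagents that add atoms: tert-butyldimethylsilyl chloride, CC(C)(C)[Si](C)(C)Cl
Why: Imidazole-promoted silylation of the secondary alcohol caps the carbinol oxygen without touching the stereocentre, and the TBS ether later prevents α-ketol isomerisation.

Step 6
Reactants: 9 methyl (2R)-3-[4-(benzyloxy)-3-(methoxymethoxy)phenyl]-2-[(tert-butyldimethylsilyl)oxy]propanoate
Product: 10 (2R)-3-[4-(benzyloxy)-3-(methoxymethoxy)phenyl]-2-[(tert-butyldimethylsilyl)oxy]-N-methoxy-N-methylpropanamide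
Conditions: MeNH(OMe)·HCl, i-PrMgCl, THF, −20 to 0 °C
Reagents that add atoms: N,O-dimethylhydroxylamine hydrochloride, CNOC.Cl
Why: Direct ester-to-Weinreb-amide aminolysis in which the chloromagnesium amide adds to the ester and expels methoxide; the hindered base at low temperature leaves the α-silyloxy stereocentre untouched.

Step 7
Reactants: 11 4-bromoresorcinol
Product: 12 2,4-bis(benzyloxy)-1-bromobenzene
Conditions: BnBr (2.2 equiv), K2CO3, DMF, rt
Reagents that add atoms: benzyl bromide (2 equiv), BrCc1ccccc1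
Why: Twofold Williamson ether synthesis, one equivalent of benzyl bromide per phenol, gives the bis-benzyl ether needed for clean bromine–lithium exchange.

Step 8
Reactants: 12 2,4-bis(benzyloxy)-1-bromobenzene; 10 (2R)-3-[4-(benzyloxy)-3-(methoxymethoxy)phenyl]-2-[(tert-butyldimethylsilyl)oxy]-N-methoxy-N-methylpropanamide
Product: 14 (2R)-1-[2,4-bis(benzyloxy)phenyl]-3-[4-(benzyloxy)-3-(methoxymethoxy)phenyl]-2-[(tert-butyldimethylsilyl)oxy]propan-1-one, via 2,4-bis(benzyloxy)phenyllithium 13 (not isolated)
Conditions: n-BuLi, THF, −78 °C; then 10, −78 to −20 °C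
Reagents that add atoms: none
Why: Bromine–lithium exchange followed by Weinreb ketone synthesis, in which the aryllithium adds once to give a chelated tetrahedral intermediate that collapses to the ketone only on work-up; addition at −78 °C outruns deprotonation at C2, so the configuration should be retained.

Step 9
Reactants: 14 (2R)-1-[2,4-bis(benzyloxy)phenyl]-3-[4-(benzyloxy)-3-(methoxymethoxy)phenyl]-2-[(tert-butyldimethylsilyl)oxy]propan-1-one
Product: 15 (2R)-2-[(tert-butyldimethylsilyl)oxy]-1-(2,4-dihydroxyphenyl)-3-[4-hydroxy-3-(methoxymethoxy)phenyl]propan-1-one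
Conditions: H2 (1 atm), Pd/C, EtOAc, rt
Reagents that add atoms: none
Why: Catalytic hydrogenolysis cleaves the three benzyl aryl ethers, whereas the electron-rich, then chelated aryl ketone, the MOM acetal and the TBS ether are inert under these neutral aprotic conditions.

Step 10
Reactants: 15 (2R)-2-[(tert-butyldimethylsilyl)oxy]-1-(2,4-dihydroxyphenyl)-3-[4-hydroxy-3-(methoxymethoxy)phenyl]propan-1-one; 16 3-chloro-3-methylbut-1-yne (2 equiv in total)
Product: 17 (2R)-2-[(tert-butyldimethylsilyl)oxy]-1-{2-hydroxy-4-[(2-methylbut-3-yn-2-yl)oxy]phenyl}-3-{3-(methoxymethoxy)-4-[(2-methylbut-3-yn-2-yl)oxy]phenyl}propan-1-one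
Conditions: 16 (2.4 equiv), DBU (2.6 equiv), CuCl2·2H2O (cat.), MeCN, 0 °C
Reagents that add atoms: 3-chloro-3-methylbut-1-yne (the second equivalent of 16), C#CC(C)(C)Cl
Why: CuCl2-catalysed O-propargylation of phenoxides by a tertiary propargylic chloride, one molecule of 16 being consumed at O4' and a second at O4; the 2'-OH is hydrogen-bonded to the ketone and far less nucleophilic, so only these two oxygens should be alkylated.

Step 11
Reactants: 17 (2R)-2-[(tert-butyldimethylsilyl)oxy]-1-{2-hydroxy-4-[(2-methylbut-3-yn-2-yl)oxy]phenyl}-3-{3-(methoxymethoxy)-4-[(2-methylbut-3-yn-2-yl)oxy]phenyl}propan-1-one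
Product: 18 (2R)-2-[(tert-butyldimethylsilyl)oxy]-1-{2-hydroxy-4-[(2-methylbut-3-en-2-yl)oxy]phenyl}-3-{3-(methoxymethoxy)-4-[(2-methylbut-3-en-2-yl)oxy]phenyl}propan-1-one
Conditions: H2 (1 atm), Pd/CaCO3 poisoned with Pb(OAc)2, quinoline, EtOAc, rt
Reagents that add atoms: none
Why: Lindlar-type semi-hydrogenation over the lead-poisoned catalyst should stop at the terminal alkenes, converting both alkynes into 1,1-dimethylallyl ethers without reducing the ketone or cleaving the allylic C–O bonds.

Step 12
Reactants: 18 (2R)-2-[(tert-butyldimethylsilyl)oxy]-1-{2-hydroxy-4-[(2-methylbut-3-en-2-yl)oxy]phenyl}-3-{3-(methoxymethoxy)-4-[(2-methylbut-3-en-2-yl)oxy]phenyl}propan-1-one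
Product: 20 (2R)-2-[(tert-butyldimethylsilyl)oxy]-1-[2,4-dihydroxy-3-(3-methylbut-2-en-1-yl)phenyl]-3-[4-hydroxy-3-(methoxymethoxy)-5-(3-methylbut-2-en-1-yl)phenyl]propan-1-one, via ring-B-rearranged monoether 19 (not isolated)
Conditions: PhNEt2, 140 °C, Ar
Reagents that add atoms: none
Why: Each O–CMe2–CH=CH2 unit should migrate by a concerted suprafacial [3,3] shift in which the vinyl terminus attacks the ring carbon next to the ether oxygen as the O–CMe2 bond is severed (six-centre, chair-like array), and the ortho-dienone so formed enolises back to an aromatic phenol. This is the aromatic Claisen rearrangement of tertiary allyl aryl ethers, an established route to ortho-prenyl phenols including 3-prenyl-2,4-dihydroxyaryl ketones; allylic transposition turns the O-bound reverse-prenyl unit into a C-bound linear prenyl group, and the quaternary carbinol carbon lets such ethers rearrange well below the temperatures simple allyl ethers need. No ring is closed and no stereocentre is created; the silylated C2 centre is a spectator, and the weakly basic solvent scavenges traces of acid that would ionise the tertiary ethers or close the new prenyl phenols to chromans, while being too weak a base to enolise the ketone. Site selectivity is needed on both rings: on ring B the second ortho position (C3) carries the OMOM group, so only C5 can accept the allyl unit and rearomatise. On ring A the chelate between the 2'-hydroxyl and the carbonyl oxygen gives the C3'–C4' bond the greater double-bond character, which should steer the allyl unit to C3' (flanked by both oxygens) in preference to C5'.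

Step 13
Reactants: 20 (2R)-2-[(tert-butyldimethylsilyl)oxy]-1-[2,4-dihydroxy-3-(3-methylbut-2-en-1-yl)phenyl]-3-[4-hydroxy-3-(methoxymethoxy)-5-(3-methylbut-2-en-1-yl)phenyl]propan-1-one
Product: 21 (2R)-1-[2,4-dihydroxy-3-(3-methylbut-2-en-1-yl)phenyl]-3-[3,4-dihydroxy-5-(3-methylbut-2-en-1-yl)phenyl]-2-hydroxypropan-1-one (CNP0286988.1)
Conditions: 3 M aq. HCl, MeOH, rt
Reagents that add atoms: none
Why: Acid-catalysed acetal exchange cleaves the aryl MOM ether and acid-catalysed methanolysis cleaves the secondary silyl ether in the same pot; dilute acid at room temperature is commonly tolerated by ortho-prenyl phenols and does not enolise the ketol, so the (R) centre and both double bonds should survive.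

Compound list
1 | 5-bromosalicylaldehyde | O=Cc1cc(Br)ccc1O | starting material
2 | 2-(benzyloxy)-5-bromobenzaldehyde | O=Cc1cc(Br)ccc1OCc1ccccc1 | intermediate
3 | 2-(benzyloxy)-5-bromophenyl formate | O=COc1cc(Br)ccc1OCc1ccccc1 | intermediate (not isolated)
4 | 2-(benzyloxy)-5-bromophenol | Oc1cc(Br)ccc1OCc1ccccc1 | intermediate
5 | 1-(benzyloxy)-4-bromo-2-(methoxymethoxy)benzene | COCOc1cc(Br)ccc1OCc1ccccc1 | intermediate
6 | methyl (R)-glycidate | COC(=O)[C@H]1CO1 | starting material
7 | 4-(benzyloxy)-3-(methoxymethoxy)phenylmagnesium bromide | COCOc1cc([Mg]Br)ccc1OCc1ccccc1 | intermediate (not isolated)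
8 | methyl (2R)-3-[4-(benzyloxy)-3-(methoxymethoxy)phenyl]-2-hydroxypropanoate | COC(=O)[C@H](O)Cc1ccc(OCc2ccccc2)c(OCOC)c1 | intermediate
9 | methyl (2R)-3-[4-(benzyloxy)-3-(methoxymethoxy)phenyl]-2-[(tert-butyldimethylsilyl)oxy]propanoate | COC(=O)[C@H](O[Si](C)(C)C(C)(C)C)Cc1ccc(OCc2ccccc2)c(OCOC)c1 | intermediate
10 | (2R)-3-[4-(benzyloxy)-3-(methoxymethoxy)phenyl]-2-[(tert-butyldimethylsilyl)oxy]-N-methoxy-N-methylpropanamide | CON(C)C(=O)[C@H](O[Si](C)(C)C(C)(C)C)Cc1ccc(OCc2ccccc2)c(OCOC)c1 | intermediate
11 | 4-bromoresorcinol | Oc1ccc(Br)c(O)c1 | starting material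
12 | 2,4-bis(benzyloxy)-1-bromobenzene | Brc1ccc(OCc2ccccc2)cc1OCc1ccccc1 | intermediate
13 | 2,4-bis(benzyloxy)phenyllithium | [Li]c1ccc(OCc2ccccc2)cc1OCc1ccccc1 | intermediate (not isolated)
14 | (2R)-1-[2,4-bis(benzyloxy)phenyl]-3-[4-(benzyloxy)-3-(methoxymethoxy)phenyl]-2-[(tert-butyldimethylsilyl)oxy]propan-1-one | O=C([C@H](O[Si](C)(C)C(C)(C)C)Cc1ccc(OCc2ccccc2)c(OCOC)c1)c1ccc(OCc2ccccc2)cc1OCc1ccccc1 | intermediate
15 | (2R)-2-[(tert-butyldimethylsilyl)oxy]-1-(2,4-dihydroxyphenyl)-3-[4-hydroxy-3-(methoxymethoxy)phenyl]propan-1-one | O=C([C@H](O[Si](C)(C)C(C)(C)C)Cc1ccc(O)c(OCOC)c1)c1ccc(O)cc1O | intermediate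
16 | 3-chloro-3-methylbut-1-yne | C#CC(C)(C)Cl | starting material
17 | (2R)-2-[(tert-butyldimethylsilyl)oxy]-1-{2-hydroxy-4-[(2-methylbut-3-yn-2-yl)oxy]phenyl}-3-{3-(methoxymethoxy)-4-[(2-methylbut-3-yn-2-yl)oxy]phenyl}propan-1-one | C#CC(C)(C)Oc1ccc(C(=O)[C@H](O[Si](C)(C)C(C)(C)C)Cc2ccc(OC(C)(C)C#C)c(OCOC)c2)c(O)c1 | intermediate
18 | (2R)-2-[(tert-butyldimethylsilyl)oxy]-1-{2-hydroxy-4-[(2-methylbut-3-en-2-yl)oxy]phenyl}-3-{3-(methoxymethoxy)-4-[(2-methylbut-3-en-2-yl)oxy]phenyl}propan-1-one (key-step precursor) | C=CC(C)(C)Oc1ccc(C(=O)[C@H](O[Si](C)(C)C(C)(C)C)Cc2ccc(OC(C)(C)C=C)c(OCOC)c2)c(O)c1 | intermediate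
19 | (2R)-2-[(tert-butyldimethylsilyl)oxy]-1-{2-hydroxy-4-[(2-methylbut-3-en-2-yl)oxy]phenyl}-3-[4-hydroxy-3-(methoxymethoxy)-5-(3-methylbut-2-en-1-yl)phenyl]propan-1-one (ring-B-rearranged monoether) | C=CC(C)(C)Oc1ccc(C(=O)[C@H](O[Si](C)(C)C(C)(C)C)Cc2cc(CC=C(C)C)c(O)c(OCOC)c2)c(O)c1 | intermediate (not isolated)
20 | (2R)-2-[(tert-butyldimethylsilyl)oxy]-1-[2,4-dihydroxy-3-(3-methylbut-2-en-1-yl)phenyl]-3-[4-hydroxy-3-(methoxymethoxy)-5-(3-methylbut-2-en-1-yl)phenyl]propan-1-one (key-step product) | CC(C)=CCc1cc(C[C@@H](O[Si](C)(C)C(C)(C)C)C(=O)c2ccc(O)c(CC=C(C)C)c2O)cc(OCOC)c1O | intermediate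
21 | (2R)-1-[2,4-dihydroxy-3-(3-methylbut-2-en-1-yl)phenyl]-3-[3,4-dihydroxy-5-(3-methylbut-2-en-1-yl)phenyl]-2-hydroxypropan-1-one (CNP0286988.1) | CC(C)=CCc1cc(C[C@@H](O)C(=O)c2ccc(O)c(CC=C(C)C)c2O)cc(O)c1O | target

Total step count: 13.
Longest linear sequence: 12 steps (steps 1–6 and 8–13, from 5-bromosalicylaldehyde); step 7 is the one-step ring A branch.

Steps most likely to fail

Step 12 (key step). The ring A ether may deliver its allyl unit to C5' in competition with C3'. Either tertiary ether may ionise and shed isoprene instead of rearranging, and prolonged heating may erode the configuration at C2. The fallback installs the ring A prenyl group by directed ortho-metalation before the fragments are joined and keeps only the unambiguous ring B rearrangement, run at the amide stage where C2 is far less acidic. Setting out from Weinreb amide 10, hydrogenolysis (H2, Pd/C, EtOAc) should give the phenolic Weinreb amide F1. CuCl2-catalysed alkylation with 16 and DBU should give the 1,1-dimethylpropargyl ether F2, and semi-hydrogenation over Pd/CaCO3 poisoned with Pb(OAc)2 should give the 1,1-dimethylallyl ether F3. Heating F3 in PhNEt2 should give the 5-prenyl phenol F4, since only C5 is open, and MOMCl/i-Pr2NEt should then give the bis-MOM Weinreb amide F5. Separately, resorcinol (Oc1cccc(O)c1) with MOMCl/NaH should give 1,3-bis(methoxymethoxy)benzene F6. n-BuLi in THF at 0 °C should lithiate the position between the two OMOM groups to give 2,6-bis(methoxymethoxy)phenyllithium F7, which with CuI and prenyl bromide (CC(C)=CCBr) should give 1,3-bis(methoxymethoxy)-2-prenylbenzene F8. A second ortho-lithiation (n-BuLi, TMEDA, THF, 0 °C) next to one OMOM group should give 2,4-bis(methoxymethoxy)-3-prenylphenyllithium F9, and its addition to F5 at −78 °C should give the fully protected diprenyl ketone F10. Acidic methanolysis of F10 (3 M aq. HCl, MeOH, rt) removes the four MOM groups and the TBS group and rejoins the route at target 21.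

Step 13. Under protic acid the prenyl double bonds may be protonated and trapped by the neighbouring phenols (closure to 2,2-dimethylchromans) or by methanol before the silyl ether at C2 is fully cleaved. The fallback uses two orthogonal cleavages without protic acid. Setting out from 20, ZnBr2 and n-PrSH in CH2Cl2 at 0 °C (Lewis acid–thiol acetal cleavage, complete within minutes) should remove the MOM group and give the α-silyloxy tetraphenol F11. Et3N·3HF in MeCN at rt (fluoride-driven desilylation under near-neutral conditions) should then give target 21.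

Step 10. O-alkylation may be incomplete or unselective across the three phenols: the hindered O4 next to the OMOM group may lag and the chelated 2'-OH may begin to react. The tertiary chloride may eliminate, and long exposure to DBU may epimerise C2. The fallback is a Tsuji–Trost O-allylation that installs the tertiary allyl ethers directly. Setting out from triol 15, two equivalents of tert-butyl 2-methylbut-3-en-2-yl carbonate (C=CC(C)(C)OC(=O)OC(C)(C)C) and Pd(PPh3)4 in THF at 0 °C should give the bis(1,1-dimethylallyl) ether 18, by attack of the phenoxides on the more substituted terminus of the 1,1-dimethylallyl–palladium intermediate. This by-passes 17 and step 11, and no compound outside the list is made.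

Further compounds
F1 | step 12 | (2R)-2-[(tert-butyldimethylsilyl)oxy]-3-[4-hydroxy-3-(methoxymethoxy)phenyl]-N-methoxy-N-methylpropanamide | CON(C)C(=O)[C@H](O[Si](C)(C)C(C)(C)C)Cc1ccc(O)c(OCOC)c1
F2 | step 12 | (2R)-2-[(tert-butyldimethylsilyl)oxy]-N-methoxy-3-{3-(methoxymethoxy)-4-[(2-methylbut-3-yn-2-yl)oxy]phenyl}-N-methylpropanamide | CON(C)C(=O)[C@H](O[Si](C)(C)C(C)(C)C)Cc1ccc(OC(C)(C)C#C)c(OCOC)c1
F3 | step 12 | (2R)-2-[(tert-butyldimethylsilyl)oxy]-N-methoxy-3-{3-(methoxymethoxy)-4-[(2-methylbut-3-en-2-yl)oxy]phenyl}-N-methylpropanamide | CON(C)C(=O)[C@H](O[Si](C)(C)C(C)(C)C)Cc1ccc(OC(C)(C)C=C)c(OCOC)c1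
F4 | step 12 | (2R)-2-[(tert-butyldimethylsilyl)oxy]-3-[4-hydroxy-3-(methoxymethoxy)-5-(3-methylbut-2-en-1-yl)phenyl]-N-methoxy-N-methylpropanamide | CON(C)C(=O)[C@H](O[Si](C)(C)C(C)(C)C)Cc1cc(CC=C(C)C)c(O)c(OCOC)c1
F5 | step 12 | (2R)-3-[3,4-bis(methoxymethoxy)-5-(3-methylbut-2-en-1-yl)phenyl]-2-[(tert-butyldimethylsilyl)oxy]-N-methoxy-N-methylpropanamide | CON(C)C(=O)[C@H](O[Si](C)(C)C(C)(C)C)Cc1cc(CC=C(C)C)c(OCOC)c(OCOC)c1
F6 | step 12 | 1,3-bis(methoxymethoxy)benzene | COCOc1cccc(OCOC)c1
F7 | step 12 | 2,6-bis(methoxymethoxy)phenyllithium | [Li]c1c(OCOC)cccc1OCOC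
F8 | step 12 | 1,3-bis(methoxymethoxy)-2-(3-methylbut-2-en-1-yl)benzene | COCOc1cccc(OCOC)c1CC=C(C)C
F9 | step 12 | 2,4-bis(methoxymethoxy)-3-(3-methylbut-2-en-1-yl)phenyllithium | [Li]c1ccc(OCOC)c(CC=C(C)C)c1OCOC
F10 | step 12 | (2R)-1-[2,4-bis(methoxymethoxy)-3-(3-methylbut-2-en-1-yl)phenyl]-3-[3,4-bis(methoxymethoxy)-5-(3-methylbut-2-en-1-yl)phenyl]-2-[(tert-butyldimethylsilyl)oxy]propan-1-one | COCOc1ccc(C(=O)[C@H](O[Si](C)(C)C(C)(C)C)Cc2cc(CC=C(C)C)c(OCOC)c(OCOC)c2)c(OCOC)c1CC=C(C)C
F11 | step 13 | (2R)-2-[(tert-butyldimethylsilyl)oxy]-1-[2,4-dihydroxy-3-(3-methylbut-2-en-1-yl)phenyl]-3-[3,4-dihydroxy-5-(3-methylbut-2-en-1-yl)phenyl]propan-1-one | CC(C)=CCc1cc(C[C@@H](O[Si](C)(C)C(C)(C)C)C(=O)c2ccc(O)c(CC=C(C)C)c2O)cc(O)c1O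
F0 | step 10 | none | none
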